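**Plan**

Ring numbering: C1 (C=O), C2=C3, C4, C5 (carbinol), C6. The feature used is that C1–C2–C3 can be folded into the cyclopropane of a bicyclo[3.1.0]hexan-1-ol (C1 carbinol carbon, C2 the CH2, C3 the bridgehead CH). Its cyclopentane is C1–C3–C4–C5–C6, and breaking the shared C1–C3 bond turns that five-membered ring into the six-membered enone ring.
Retrosynthesis: the protecting groups are removed, C2=C3 is traced to a C3 chloride, and the chloride to the bicyclic cyclopropanol (C1–C3 re-formed). C1–C3 and C1–C2 are then cut together to an acyclic hex-5-enoate (ester carbon = C1, CH2=CH = C2/C3).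
Further cuts: the bond between the side-chain carbonyl carbon and its C17 chain (Weinreb amide plus Grignard reagent), and the C4–C5 bond (Barbier allylation of dimethyl 3-oxopentanedioate).
Forward order: C5 is built first, its two acetate arms are differentiated, and the C17 chain is joined. Cyclopentane and cyclopropane then close in one operation, and the cyclohexenone arises by oxidative ring expansion and loss of HCl.
Stereochemistry: C5 comes from a cinchona-catalysed desymmetrising methanolysis of the prochiral glutaric anhydride, and no bond to it is broken afterwards. The Z-alkene comes from syn semi-hydrogenation of an alkyne, and the two ring-fusion centres are transient.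

Key step: step 11

Assumption: the catalyst of step 5 is taken to be the pseudo-enantiomer that delivers the (R)-half-ester. No close analogy fixes the sense of attack on a 3,3-disubstituted anhydride, so it is to be checked by correlation.
Remark: the descriptor at the quaternary carbon alternates between R and S along the route only because the ranking of its substituents changes.

Step 1
Reactants: 1 dimethyl 3-oxopentanedioate; 2 allyl bromide
Product: 4 dimethyl 3-hydroxy-3-(prop-2-en-1-yl)pentanedioate, via allylzinc bromide 3 (not isolated)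
Conditions: Zn dust (2 equiv), THF/sat. aq NH4Cl, 0 °C to rt
Reagents that add atoms: none
Why: Aqueous Barbier allylation, in which the allylzinc species adds to the ketone in a near-neutral medium and so avoids the enolate formation that would stop an allyl Grignard reagent on this doubly activated β-keto diester; the new carbinol carbon is prochiral, so no stereocentre arises.

Step 2
Reactants: 4 dimethyl 3-hydroxy-3-(prop-2-en-1-yl)pentanedioate
Product: 5 dimethyl 3-(prop-2-en-1-yl)-3-(triethylsilyloxy)pentanedioate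
Conditions: TESOTf (1.5 equiv), 2,6-lutidine (2 equiv), CH2Cl2, 0 °C to rt
Reagents that add atoms: triethylsilyl trifluoromethanesulfonate, CC[Si](CC)(CC)OS(=O)(=O)C(F)(F)F
Why: Silyl-triflate silylation of a hindered tertiary alcohol; the TES ether blocks retro-aldol cleavage in every later basic step and is still labile enough to leave at the end.

Step 3
Reactants: 5 dimethyl 3-(prop-2-en-1-yl)-3-(triethylsilyloxy)pentanedioate
Product: 6 3-(prop-2-en-1-yl)-3-(triethylsilyloxy)pentanedioic acid
Conditions: LiOH (4 equiv), THF/MeOH/H2O, rt; then cold 1 M HCl to pH 4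
Reagents that add atoms: lithium hydroxide, [Li+].[OH-]
Why: Saponification of two primary-alkyl methyl esters as practised for 3-silyloxyglutarates; silyloxide is too poor a leaving group for E1cB loss here, and brief cold acidification should spare the tertiary TES ether.

Step 4
Reactants: 6 3-(prop-2-en-1-yl)-3-(triethylsilyloxy)pentanedioic acid
Product: 7 4-(prop-2-en-1-yl)-4-(triethylsilyloxy)oxane-2,6-dione (the 3-allyl-3-silyloxyglutaric anhydride)
Conditions: Ac2O (3 equiv), toluene, 50 °C; evaporation
Reagents that add atoms: none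
Why: Cyclodehydration of a glutaric acid through the mixed acetic anhydride, with closure of the six-membered anhydride helped by the gem-disubstituted central carbon.

Step 5
Reactants: 7 4-(prop-2-en-1-yl)-4-(triethylsilyloxy)oxane-2,6-dione
Product: 8 (3R)-3-(2-methoxy-2-oxoethyl)-3-(triethylsilyloxy)hex-5-enoic acid
Conditions: (DHQD)2AQN or (DHQ)2AQN (hydroquinidine or hydroquinine anthraquinone-1,4-diyl diether, 0.2 equiv, pseudo-enantiomer chosen for the configuration of 8), MeOH (10 equiv), Et2O, −40 °C
Reagents that add atoms: methanol, CO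
Why: Cinchona-alkaloid-catalysed alcoholytic desymmetrisation of a prochiral glutaric anhydride, in which the quinuclidine nitrogen activates methanol as a general base inside a chiral pocket; this choice between the two enantiotopic carbonyl groups sets C5, and the anhydride should offer one dominant half-chair with the silyloxy group axial and the allyl group equatorial.

Step 6
Reactants: 8 (3R)-3-(2-methoxy-2-oxoethyl)-3-(triethylsilyloxy)hex-5-enoic acid
Product: 10 methyl (3R)-3-{2-[methoxy(methyl)amino]-2-oxoethyl}-3-(triethylsilyloxy)hex-5-enoate, via acyl imidazolide 9 (not isolated)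
Conditions: CDI (1.2 equiv), CH2Cl2, 0 °C to rt; then MeNHOMe·HCl (1.5 equiv), rt
Reagents that add atoms: N,O-dimethylhydroxylamine hydrochloride, CNOC.Cl; 1,1'-carbonyldiimidazole, O=C(n1ccnc1)n1ccnc1 (its imidazolyl group stays only in 9)
Why: Amide coupling through the acyl imidazolide (Weinreb amide formation) under nearly neutral conditions, which leave the methyl ester, the TES ether and the non-epimerisable quaternary centre untouched.

Step 7
Reactants: 11 dec-1-yne; 12 1,7-dibromoheptane
Product: 14 1-bromoheptadec-8-yne, via lithium dec-1-yn-1-ide 13 (not isolated)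
Conditions: nBuLi, THF, −78 °C; then 12 (3 equiv), DMPU, −78 °C to rt
Reagents that add atoms: none
Why: SN2 alkylation of a lithium acetylide with a primary dibromide, the excess of which favours monoalkylation and can be recovered by distillation.

Step 8
Reactants: 14 1-bromoheptadec-8-yne
Product: 15 (Z)-1-bromoheptadec-8-ene
Conditions: H2 (1 atm), Pd/CaCO3 poisoned with Pb(OAc)2, quinoline, hexane, rt
Reagents that add atoms: none
Why: Syn semi-hydrogenation of an internal alkyne on poisoned palladium, which delivers both hydrogens to one face and so gives the Z-alkene without touching the primary bromide.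

Step 9
Reactants: 10 methyl (3R)-3-{2-[methoxy(methyl)amino]-2-oxoethyl}-3-(triethylsilyloxy)hex-5-enoate; 15 (Z)-1-bromoheptadec-8-ene
Product: 17 methyl (3R)-3-[(10Z)-2-oxononadec-10-en-1-yl]-3-(triethylsilyloxy)hex-5-enoate, via (Z)-heptadec-8-en-1-ylmagnesium bromide 16 (not isolated)
Conditions: 15, Mg turnings, THF, rt to 40 °C; then 10 (1.2 equiv of 16), THF, −40 to 0 °C; aq NH4Cl
Reagents that add atoms: none
Why: Weinreb ketone synthesis, in which the magnesium-chelated tetrahedral adduct survives until the quench and so excludes over-addition, while at low temperature the N-methoxy amide reacts ahead of the methyl ester, as known for glutarate-derived ester amides.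

Step 10
Reactants: 17 methyl (3R)-3-[(10Z)-2-oxononadec-10-en-1-yl]-3-(triethylsilyloxy)hex-5-enoate
Product: 18 methyl (3R)-3-({2-[(8Z)-heptadec-8-en-1-yl]-1,3-dioxolan-2-yl}methyl)-3-(triethylsilyloxy)hex-5-enoate
Conditions: TMSOCH2CH2OTMS (3 equiv), TMSOTf (0.1 equiv), CH2Cl2, −78 to −20 °C; pyridine quench
Reagents that add atoms: 1,2-bis(trimethylsilyloxy)ethane, C[Si](C)(C)OCCO[Si](C)(C)C
Why: Noyori ketalisation, an aprotic silyl-triflate-catalysed exchange driven by formation of hexamethyldisiloxane; it needs neither water removal nor a protic acid, so the β-silyloxy ketone should neither desilylate nor eliminate.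

Step 11
Reactants: 18 methyl (3R)-3-({2-[(8Z)-heptadec-8-en-1-yl]-1,3-dioxolan-2-yl}methyl)-3-(triethylsilyloxy)hex-5-enoate
Product: 22 (1R,3S,5R)-3-({2-[(8Z)-heptadec-8-en-1-yl]-1,3-dioxolan-2-yl}methyl)-3-(triethylsilyloxy)bicyclo[3.1.0]hexan-1-ol (one ring-fusion diastereomer drawn; the 1S,3S,5S isomer serves equally), via titanacyclopropane 19 (not isolated), via oxatitanacyclopentane 20 (not isolated), via beta-titanio ketone 21 (not isolated)
Conditions: Ti(OiPr)4 (1.2 equiv), c-C5H9MgCl (4 equiv, 2 M in Et2O, added over 2 h), THF, 0 °C to rt; then H2O, filtration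
Reagents that add atoms: none
Why: Two equivalents of c-C5H9MgCl turn Ti(OiPr)4 into the cyclopentene complex of divalent titanium, which passes the metal to the monosubstituted alkene of 18 by ligand exchange and gives titanacyclopropane 19; this is the intramolecular Kulinkovich cyclopropanation of an alkenyl ester, known for hex-5-enoates. The more substituted Ti–C bond of 19 adds to the ester carbonyl in a 5-exo-trig closure (C1–C3, cyclopentane) to give oxatitanacyclopentane 20, methoxide shifts to titanium to leave β-titanio ketone 21, and the remaining Ti–CH2 bond attacks that ketone in a 3-exo-trig closure (C1–C2, cyclopropane). The two new stereocentres C1 and C3 are tied to each other by ring strain, since a cyclopropane can be fused to a cyclopentane only in the cis sense. Their relation to C5 depends on which alkene face the quaternary centre exposes, a weak substrate control that need not be high, because C1 becomes a carbonyl carbon in step 12 and C3 an sp2 carbon in step 13, so both ring-fusion diastereomers lead to one enone. Three selectivities are needed: only the terminal alkene may take up titanium (the 1,2-disubstituted Z-alkene does not displace cyclopentene), only one carbonyl group may be within reach (the second arm, equally distant from the alkene, is a ketal), and ring closure must outrun attack of the cyclopentene complex or the Grignard reagent on the ester (slow addition and the gem-disubstituted C5 favour the intramolecular path). The TES ether keeps the tertiary oxygen from triggering retro-aldol cleavage under these basic conditions.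

Step 12
Reactants: 22 (1R,3S,5R)-3-({2-[(8Z)-heptadec-8-en-1-yl]-1,3-dioxolan-2-yl}methyl)-3-(triethylsilyloxy)bicyclo[3.1.0]hexan-1-ol
Product: 23 (5S)-3-chloro-5-({2-[(8Z)-heptadec-8-en-1-yl]-1,3-dioxolan-2-yl}methyl)-5-(triethylsilyloxy)cyclohexan-1-one (both C3 epimers)
Conditions: FeCl3 (2.5 equiv), pyridine (1.5 equiv), DMF, 0 °C to rt
Reagents that add atoms: iron trichloride, Cl[Fe](Cl)Cl
Why: FeCl3-mediated oxidative ring expansion of a bicyclic cyclopropanol, in which one-electron oxidation of the iron alkoxide cleaves the strained internal C1–C3 bond (secondary ring-enlarged radical rather than a primary exocyclic one) and a second FeCl3 transfers chlorine to C3, while DMF and pyridine temper the Lewis acidity and take up the HCl so that ketal and TES ether should survive.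

Step 13
Reactants: 23 (5S)-3-chloro-5-({2-[(8Z)-heptadec-8-en-1-yl]-1,3-dioxolan-2-yl}methyl)-5-(triethylsilyloxy)cyclohexan-1-one
Product: 24 (5S)-5-({2-[(8Z)-heptadec-8-en-1-yl]-1,3-dioxolan-2-yl}methyl)-5-(triethylsilyloxy)cyclohex-2-en-1-one
Conditions: NaOAc (5 equiv), MeOH, rt to 40 °C
Reagents that add atoms: none
Why: E1cB dehydrochlorination of a β-chloro ketone, in which both C3 epimers converge and chloride leaves from the C2 enolate far faster than silyloxide could leave from the C6 enolate, so the alkene can only appear at C2=C3.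

Step 14
Reactants: 24 (5S)-5-({2-[(8Z)-heptadec-8-en-1-yl]-1,3-dioxolan-2-yl}methyl)-5-(triethylsilyloxy)cyclohex-2-en-1-one
Product: 25 (5R)-5-hydroxy-5-[(10Z)-2-oxononadec-10-en-1-yl]cyclohex-2-en-1-one
Conditions: 1 M aq HCl/THF (1:4), 0 °C to rt, stopped as soon as the ketal is consumed
Reagents that add atoms: water, O
Why: Acid-catalysed hydrolysis of the dioxolane together with protodesilylation of the TES ether in one operation, under dilute acid at or below room temperature, where tertiary aldols normally do not dehydrate; C5 is not involved.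

**Compound list**

1 | dimethyl 3-oxopentanedioate | COC(=O)CC(=O)CC(=O)OC | starting material
2 | allyl bromide | C=CCBr | starting material
3 | allylzinc bromide | C=CC[Zn]Br | intermediate
4 | dimethyl 3-hydroxy-3-(prop-2-en-1-yl)pentanedioate | COC(=O)CC(O)(CC=C)CC(=O)OC | intermediate
5 | dimethyl 3-(prop-2-en-1-yl)-3-(triethylsilyloxy)pentanedioate | COC(=O)CC(CC=C)(O[Si](CC)(CC)CC)CC(=O)OC | intermediate
6 | 3-(prop-2-en-1-yl)-3-(triethylsilyloxy)pentanedioic acid | OC(=O)CC(CC=C)(O[Si](CC)(CC)CC)CC(=O)O | intermediate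
7 | 4-(prop-2-en-1-yl)-4-(triethylsilyloxy)oxane-2,6-dione | O=C1CC(CC=C)(O[Si](CC)(CC)CC)CC(=O)O1 | intermediate
8 | (3R)-3-(2-methoxy-2-oxoethyl)-3-(triethylsilyloxy)hex-5-enoic acid | OC(=O)C[C@](O[Si](CC)(CC)CC)(CC=C)CC(=O)OC | intermediate
9 | methyl (3R)-3-[2-(imidazol-1-yl)-2-oxoethyl]-3-(triethylsilyloxy)hex-5-enoate (acyl imidazolide) | O=C(C[C@](O[Si](CC)(CC)CC)(CC=C)CC(=O)OC)n1ccnc1 | intermediate
10 | methyl (3R)-3-{2-[methoxy(methyl)amino]-2-oxoethyl}-3-(triethylsilyloxy)hex-5-enoate | CON(C)C(=O)C[C@](O[Si](CC)(CC)CC)(CC=C)CC(=O)OC | intermediate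
11 | dec-1-yne | CCCCCCCCC#C | starting material
12 | 1,7-dibromoheptane | BrCCCCCCCBr | starting material
13 | lithium dec-1-yn-1-ide | CCCCCCCCC#C[Li] | intermediate
14 | 1-bromoheptadec-8-yne | CCCCCCCCC#CCCCCCCCBr | intermediate
15 | (Z)-1-bromoheptadec-8-ene | CCCCCCCC/C=C\CCCCCCCBr | intermediate
16 | (Z)-heptadec-8-en-1-ylmagnesium bromide | CCCCCCCC/C=C\CCCCCCC[Mg]Br | intermediate
17 | methyl (3R)-3-[(10Z)-2-oxononadec-10-en-1-yl]-3-(triethylsilyloxy)hex-5-enoate | CCCCCCCC/C=C\CCCCCCCC(=O)C[C@](O[Si](CC)(CC)CC)(CC=C)CC(=O)OC | intermediate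
18 | methyl (3R)-3-({2-[(8Z)-heptadec-8-en-1-yl]-1,3-dioxolan-2-yl}methyl)-3-(triethylsilyloxy)hex-5-enoate | CCCCCCCC/C=C\CCCCCCCC1(OCCO1)C[C@](O[Si](CC)(CC)CC)(CC=C)CC(=O)OC | intermediate
19 | diisopropoxytitanacyclopropane formed on the terminal alkene of 18 | CCCCCCCC/C=C\CCCCCCCC1(OCCO1)C[C@](O[Si](CC)(CC)CC)(CC2C[Ti]2(OC(C)C)OC(C)C)CC(=O)OC | intermediate
20 | cyclopentane-fused 2-oxatitanacyclopentane (C1–C3 bond formed, methoxy still on C1) | CCCCCCCC/C=C\CCCCCCCC1(OCCO1)C[C@]2(O[Si](CC)(CC)CC)CC3C[Ti](OC(C)C)(OC(C)C)OC3(OC)C2 | intermediate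
21 | 2-(titaniomethyl)cyclopentanone (β-titanio ketone, methoxide on titanium) | CCCCCCCC/C=C\CCCCCCCC1(OCCO1)C[C@]2(O[Si](CC)(CC)CC)CC(C[Ti](OC)(OC(C)C)OC(C)C)C(=O)C2 | intermediate
22 | (1R,3S,5R)-3-({2-[(8Z)-heptadec-8-en-1-yl]-1,3-dioxolan-2-yl}methyl)-3-(triethylsilyloxy)bicyclo[3.1.0]hexan-1-ol | CCCCCCCC/C=C\CCCCCCCC1(OCCO1)C[C@]2(O[Si](CC)(CC)CC)C[C@H]3C[C@@]3(O)C2 | intermediate
23 | (5S)-3-chloro-5-({2-[(8Z)-heptadec-8-en-1-yl]-1,3-dioxolan-2-yl}methyl)-5-(triethylsilyloxy)cyclohexan-1-one (both C3 epimers) | CCCCCCCC/C=C\CCCCCCCC1(OCCO1)C[C@]2(O[Si](CC)(CC)CC)CC(Cl)CC(=O)C2 | intermediate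
24 | (5S)-5-({2-[(8Z)-heptadec-8-en-1-yl]-1,3-dioxolan-2-yl}methyl)-5-(triethylsilyloxy)cyclohex-2-en-1-one | CCCCCCCC/C=C\CCCCCCCC1(OCCO1)C[C@]2(O[Si](CC)(CC)CC)CC=CC(=O)C2 | intermediate
25 | (5R)-5-hydroxy-5-[(10Z)-2-oxononadec-10-en-1-yl]cyclohex-2-en-1-one | CCCCCCCC/C=C\CCCCCCCC(=O)C[C@]1(O)CC=CC(=O)C1 | target

**Step count**

Total step count: 14. Longest linear sequence: 12 (steps 1–6 and 9–14, from dimethyl 3-oxopentanedioate); steps 7 and 8 form a two-step side branch.

**Steps most likely to fail**

Risk 1 (step 5). The catalyst may discriminate poorly between the two enantiotopic carbonyl groups, because the prochiral carbon carries two non-hydrogen substituents, and the sense of attack is not secured by analogy. The fallback replaces catalysis by a covalent auxiliary with physical separation. It sets out from anhydride 7, which is opened with the lithium salt of (4S)-4-benzyl-1,3-oxazolidin-2-one (nBuLi, THF, −78 °C). This gives 5-[(4S)-4-benzyl-2-oxo-1,3-oxazolidin-3-yl]-5-oxo-3-(prop-2-en-1-yl)-3-(triethylsilyloxy)pentanoic acid F1 as a pair of C3 epimers. TMSCHN2 (toluene/MeOH, 0 °C) then esterifies the acid. Chromatography or crystallisation separates methyl (3R)-3-{2-[(4S)-4-benzyl-2-oxo-1,3-oxazolidin-3-yl]-2-oxoethyl}-3-(triethylsilyloxy)hex-5-enoate F2 from its (3R→3S) epimer, methyl (3S)-3-{2-[(4S)-4-benzyl-2-oxo-1,3-oxazolidin-3-yl]-2-oxoethyl}-3-(triethylsilyloxy)hex-5-enoate F3. The configuration would be secured by crystal structure analysis or correlation. LiOH/H2O2 (THF/H2O, 0 °C) then cleaves the exocyclic imide carbonyl ahead of the methyl ester, and the route is rejoined at half-ester 8.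

Risk 2 (step 11). Ligand exchange onto the alkene of a hindered, oxygen-rich substrate may be slow. The cyclopentene complex or the Grignard reagent would then consume the ester first, or base-induced loss of the silyloxy group could intervene. The fallback closes the ring by metathesis at C2=C3 and by-passes steps 11–13. It sets out from ester 18. MeNHOMe·HCl/iPrMgCl (THF, −20 °C) gives (3R)-3-({2-[(8Z)-heptadec-8-en-1-yl]-1,3-dioxolan-2-yl}methyl)-N-methoxy-N-methyl-3-(triethylsilyloxy)hex-5-enamide F4. Vinylmagnesium bromide (THF, 0 °C) gives (5S)-5-({2-[(8Z)-heptadec-8-en-1-yl]-1,3-dioxolan-2-yl}methyl)-5-(triethylsilyloxy)octa-1,7-dien-3-one F5. Second-generation Grubbs catalyst (CH2Cl2, 40 °C, high dilution, short reaction time) joins the two terminal alkenes, which react ahead of the internal Z-alkene, and the route is rejoined at enone 24.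

Risk 3 (step 14). The acid needed to hydrolyse the dioxolane may dehydrate the liberated tertiary aldol, and aromatisation of the ring would follow. The fallback carries the side-chain carbonyl at the alcohol oxidation level, so that the end game needs only fluoride and a neutral oxidant; it also by-passes step 10.

- It sets out from keto ester 17. NaBH4 (MeOH, −20 °C, AcOH quench) gives methyl (3R)-3-[(10Z)-2-hydroxynonadec-10-en-1-yl]-3-(triethylsilyloxy)hex-5-enoate F6 as both carbinol epimers, which is inconsequential.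
- TESOTf/2,6-lutidine gives methyl (3R)-3-(triethylsilyloxy)-3-[(10Z)-2-(triethylsilyloxy)nonadec-10-en-1-yl]hex-5-enoate F7.
- The conditions of step 11 give (3R)-3-(triethylsilyloxy)-3-[(10Z)-2-(triethylsilyloxy)nonadec-10-en-1-yl]bicyclo[3.1.0]hexan-1-ol F8.
- FeCl3/pyridine/DMF gives (5R)-3-chloro-5-(triethylsilyloxy)-5-[(10Z)-2-(triethylsilyloxy)nonadec-10-en-1-yl]cyclohexan-1-one F9.
- NaOAc/MeOH gives (5R)-5-(triethylsilyloxy)-5-[(10Z)-2-(triethylsilyloxy)nonadec-10-en-1-yl]cyclohex-2-en-1-one F10.
- HF·pyridine (THF, 0 °C) gives (5R)-5-hydroxy-5-[(10Z)-2-hydroxynonadec-10-en-1-yl]cyclohex-2-en-1-one F11.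
- Dess–Martin periodinane with NaHCO3 (CH2Cl2, 0 °C) oxidises the only oxidisable alcohol, and the route is rejoined at target 25.

**Further compounds**

F1 | step 5 | 5-[(4S)-4-benzyl-2-oxo-1,3-oxazolidin-3-yl]-5-oxo-3-(prop-2-en-1-yl)-3-(triethylsilyloxy)pentanoic acid (both C3 epimers) | O=C1OC[C@H](Cc2ccccc2)N1C(=O)CC(CC=C)(O[Si](CC)(CC)CC)CC(=O)O
F2 | step 5 | methyl (3R)-3-{2-[(4S)-4-benzyl-2-oxo-1,3-oxazolidin-3-yl]-2-oxoethyl}-3-(triethylsilyloxy)hex-5-enoate | O=C1OC[C@H](Cc2ccccc2)N1C(=O)C[C@](O[Si](CC)(CC)CC)(CC=C)CC(=O)OC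
F3 | step 5 | methyl (3S)-3-{2-[(4S)-4-benzyl-2-oxo-1,3-oxazolidin-3-yl]-2-oxoethyl}-3-(triethylsilyloxy)hex-5-enoate | O=C1OC[C@H](Cc2ccccc2)N1C(=O)C[C@@](O[Si](CC)(CC)CC)(CC=C)CC(=O)OC
F4 | step 11 | (3R)-3-({2-[(8Z)-heptadec-8-en-1-yl]-1,3-dioxolan-2-yl}methyl)-N-methoxy-N-methyl-3-(triethylsilyloxy)hex-5-enamide | CCCCCCCC/C=C\CCCCCCCC1(OCCO1)C[C@](O[Si](CC)(CC)CC)(CC=C)CC(=O)N(C)OC
F5 | step 11 | (5S)-5-({2-[(8Z)-heptadec-8-en-1-yl]-1,3-dioxolan-2-yl}methyl)-5-(triethylsilyloxy)octa-1,7-dien-3-one | CCCCCCCC/C=C\CCCCCCCC1(OCCO1)C[C@](O[Si](CC)(CC)CC)(CC=C)CC(=O)C=C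
F6 | step 14 | methyl (3R)-3-[(10Z)-2-hydroxynonadec-10-en-1-yl]-3-(triethylsilyloxy)hex-5-enoate (both carbinol epimers) | CCCCCCCC/C=C\CCCCCCCC(O)C[C@](O[Si](CC)(CC)CC)(CC=C)CC(=O)OC
F7 | step 14 | methyl (3R)-3-(triethylsilyloxy)-3-[(10Z)-2-(triethylsilyloxy)nonadec-10-en-1-yl]hex-5-enoate | CCCCCCCC/C=C\CCCCCCCC(O[Si](CC)(CC)CC)C[C@](O[Si](CC)(CC)CC)(CC=C)CC(=O)OC
F8 | step 14 | (3R)-3-(triethylsilyloxy)-3-[(10Z)-2-(triethylsilyloxy)nonadec-10-en-1-yl]bicyclo[3.1.0]hexan-1-ol (cis-fused, both ring-fusion diastereomers) | CCCCCCCC/C=C\CCCCCCCC(O[Si](CC)(CC)CC)C[C@]1(O[Si](CC)(CC)CC)CC2CC2(O)C1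
F9 | step 14 | (5R)-3-chloro-5-(triethylsilyloxy)-5-[(10Z)-2-(triethylsilyloxy)nonadec-10-en-1-yl]cyclohexan-1-one | CCCCCCCC/C=C\CCCCCCCC(O[Si](CC)(CC)CC)C[C@]1(O[Si](CC)(CC)CC)CC(Cl)CC(=O)C1
F10 | step 14 | (5R)-5-(triethylsilyloxy)-5-[(10Z)-2-(triethylsilyloxy)nonadec-10-en-1-yl]cyclohex-2-en-1-one | CCCCCCCC/C=C\CCCCCCCC(O[Si](CC)(CC)CC)C[C@]1(O[Si](CC)(CC)CC)CC=CC(=O)C1
F11 | step 14 | (5R)-5-hydroxy-5-[(10Z)-2-hydroxynonadec-10-en-1-yl]cyclohex-2-en-1-one | CCCCCCCC/C=C\CCCCCCCC(O)C[C@]1(O)CC=CC(=O)C1
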